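The target is a C2-symmetric bibenzyl. Cutting the central CH2–CH2 bond leaves one arene whose C1 holds the quaternary carbon C1' of a 1,2,2-trimethylcyclopentane. That crowded C1–C1' bond is never made: it is the C1–CO2H bond of (1S,3R)-camphoric acid, and the benzene ring is grown around the old carboxyl carbon. The key step exploits the arene pattern in which C2–O lies next to C1 and para to carbon-bearing C5. A silyl ynol ether, R–C≡C–OSi(i-Pr)3, delivers C1 and C2. Methyl coumalate delivers C3–C6 and the C5 ester. One [4+2] addition and loss of CO2 close the whole ring with this substitution pattern.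

Key step: step 9

**Numbering.** Arene: C1 (cyclopentyl), C2 (OH), C3 (OH), C4 (H), C5 (CH2), C6 (H). Cyclopentane: C1' (quaternary stereocentre), C2' (CMe2). Pyrone carbons C3–C6 keep their numbers in the arene.

**Assumption.** Enantiopure (1S,3R)-(−)-camphoric acid is purchased. Its C1 has the spatial arrangement of C1' in both halves of the target, and the enantiopurity of the target equals that of this acid.

**Design remark.** The C1 carboxyl group is carried as its methyl ester through the radical decarboxylation. A free cis-carboxyl(ate) would attack the activated C3 ester and collapse it to camphoric anhydride.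

**Handling remark.** Compounds 5–8 are small and volatile. They are extracted into pentane and concentrated cold.

Step 1
Reactants: 1 (1S,3R)-(−)-camphoric acid
Product: 2 dimethyl (1S,3R)-1,2,2-trimethylcyclopentane-1,3-dicarboxylate
Conditions: MeI (2.5 equiv), K2CO3 (2.5 equiv), DMF, rt
Reagents that add atoms: iodomethane, CI
Why: Carboxylate O-alkylation (SN2 at methyl) esterifies both acids because the new bond forms at methyl and not at the shielded C1 carbonyl carbon, where acid-catalysed esterification stalls; both stereocentres are untouched.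

Step 2
Reactants: 2 dimethyl (1S,3R)-camphorate
Product: 3 (1R,3S)-3-(methoxycarbonyl)-2,2,3-trimethylcyclopentane-1-carboxylic acid (camphoric acid 1-methyl ester; free acid at camphoric C3)
Conditions: KOH (1.2 equiv), MeOH/H2O, 60 °C; then aq. HCl
Reagents that add atoms: potassium hydroxide, [K+].[OH-]
Why: Chemoselective saponification (BAc2): hydroxide reaches the secondary C3 ester but not the C1 ester, whose carbonyl sits on quaternary C1 next to quaternary C2, and any epimerisation at C3 is harmless because that centre is deleted in step 4.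

Step 3
Reactants: 3 camphoric acid 1-methyl ester
Product: 4 1-(1,3-dioxoisoindolin-2-yl) 3-methyl (1R,3S)-2,2,3-trimethylcyclopentane-1,3-dicarboxylate
Conditions: N-hydroxyphthalimide (1.1 equiv), N,N'-diisopropylcarbodiimide (1.1 equiv), DMAP (10 mol %), CH2Cl2, rt
Reagents that add atoms: N-hydroxyphthalimide, O=C1c2ccccc2C(=O)N1O
Why: Steglich-type carbodiimide esterification gives the redox-active ester, and with C1 blocked as the methyl ester no neighbouring carboxylate can displace the N-oxyphthalimide group.

Step 4
Reactants: 4 redox-active ester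
Product: 5 methyl (1S)-1,2,2-trimethylcyclopentane-1-carboxylate
Conditions: Ru(bpy)3Cl2 (1 mol %), Hantzsch ester (1.5 equiv), t-C12H25SH (10 mol %), DMF, blue LEDs, rt
Reagents that add atoms: none
Why: Photoredox reductive decarboxylation of an N-acyloxyphthalimide: electron transfer from the reduced ruthenium complex fragments 4 into phthalimide anion, CO2 and the secondary C3 radical, which takes a hydrogen atom from the thiol/Hantzsch ester couple, while quaternary C1 is no part of the radical and stays S.

Step 5
Reactants: 5 methyl (1S)-1,2,2-trimethylcyclopentane-1-carboxylate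
Product: 6 [(1S)-1,2,2-trimethylcyclopentyl]methanol
Conditions: LiAlH4, Et2O, 0 °C to reflux
Reagents that add atoms: none
Why: Ester reduction by LiAlH4, a hydride donor small enough to reach the hindered carbonyl at reflux, in a substrate with no other reducible group.

Step 6
Reactants: 6 [(1S)-1,2,2-trimethylcyclopentyl]methanol
Product: 7 (1S)-1,2,2-trimethylcyclopentane-1-carbaldehyde
Conditions: Dess–Martin periodinane (1.2 equiv), CH2Cl2, 0 °C to rt
Reagents that add atoms: none
Why: Dess–Martin oxidation stops at the aldehyde under non-ionising conditions, so the neopentyl system cannot rearrange, and the aldehyde has no α-hydrogen through which it could epimerise.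

Step 7
Reactants: 7 (1S)-1,2,2-trimethylcyclopentane-1-carbaldehyde
Product: 8 (1S)-1-ethynyl-1,2,2-trimethylcyclopentane
Conditions: dimethyl (1-diazo-2-oxopropyl)phosphonate (1.5 equiv), K2CO3 (2 equiv), MeOH, rt
Reagents that add atoms: dimethyl (1-diazo-2-oxopropyl)phosphonate, COP(=O)(OC)C(=[N+]=[N-])C(C)=O
Why: Seyferth–Gilbert homologation in the Ohira–Bestmann form adds one carbon to a non-enolisable aldehyde under mild carbonate conditions, and the former carboxyl carbon becomes the internal alkyne carbon.

Step 8
Reactants: 8 (1S)-1-ethynyl-1,2,2-trimethylcyclopentane; 9 triisopropylsilyl triflate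
Product: 12 triisopropyl{[(1S)-1,2,2-trimethylcyclopentyl]ethynyloxy}silane, via lithium acetylide 10 (not isolated), via lithium ynolate 11 (not isolated)
Conditions: n-BuLi, THF, −78 °C; t-BuOOLi (from anhydrous t-BuOOH and LiN(SiMe3)2, THF, −78 °C), then 0 °C; 9 (1.1 equiv), −78 to 0 °C
Reagents that add atoms: tert-butyl hydroperoxide, CC(C)(C)OO; triisopropylsilyl triflate 9, CC(C)[Si](OS(=O)(=O)C(F)(F)F)(C(C)C)C(C)C
Why: Oxenoid oxygen transfer from the lithium peroxide to the terminal acetylide carbon, which lies far from the quaternary centre, gives the ynolate, and the hard, bulky silyl triflate captures it on oxygen; this is the established acetylide-oxidation route to triisopropylsilyl ynol ethers.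

Step 9
Reactants: 12 silyl ynol ether; 13 methyl coumalate (methyl 2-oxo-2H-pyran-5-carboxylate, freshly recrystallised, 2 equiv)
Product: 15 methyl 4-(triisopropylsilyloxy)-3-[(1S)-1,2,2-trimethylcyclopentyl]benzoate, via bridged lactone 14 (not isolated)
Conditions: toluene (1 M), base-washed sealed tube, Ar, 110 °C
Reagents that add atoms: none
Why: Inverse-electron-demand Diels–Alder addition followed by cycloreversion: the oxygen-raised HOMO of alkyne 12 attacks the diene C3=C4–C5=C6 of 13, whose LUMO is lowered by the lactone carbonyl and the C5 ester, in a concerted but highly asynchronous [4+2] event that gives the 2-oxabicyclo[2.2.2]octa-5,7-dien-3-one 14. The closest known reaction type is the benzannulation of methyl coumalate by ynamines, alkoxyalkynes and ketene acetals, which furnishes 4-donor-substituted benzoates. The one new ring, the benzene ring, is closed intermolecularly in the [4+2] mode through the bonds C1–C6 and C2–C3, and retro-[4+2] ejection of the pyrone lactone bridge (O1 and its carbonyl carbon) as CO2 aromatises it at the reaction temperature. No lasting stereocentre arises, since the two bridgehead centres of 14 disappear on aromatisation, and C1' merely rides along with all four of its bonds intact, so it stays S. Only regioselectivity is required: the alkyl-bearing carbon of 12 carries the larger HOMO coefficient and C6 of 13, the vinylogous acceptor terminus of both carbonyl groups, the larger LUMO coefficient, so these two carbons pair up and the ester ends 1,4 to the silyloxy group and 1,3 to the cyclopentyl group. The triisopropylsilyl group is kept because it offers no retro-ene exit and resists O-to-C migration on heating, while sp hybridisation holds the quaternary carbon further from the diene face than any alkene equivalent would.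

Step 10
Reactants: 15 methyl 4-(triisopropylsilyloxy)-3-[(1S)-1,2,2-trimethylcyclopentyl]benzoate
Product: 16 {4-(triisopropylsilyloxy)-3-[(1S)-1,2,2-trimethylcyclopentyl]phenyl}methanol
Conditions: i-Bu2AlH (2.5 equiv), CH2Cl2, −78 to 0 °C; aq. potassium sodium tartrate
Reagents that add atoms: none
Why: Ester-to-alcohol reduction with i-Bu2AlH, to which the hindered aryl silyl ether is inert.

Step 11
Reactants: 16 benzylic alcohol
Product: 17 {4-(bromomethyl)-2-[(1S)-1,2,2-trimethylcyclopentyl]phenoxy}triisopropylsilane
Conditions: CBr4 (1.2 equiv), PPh3 (1.2 equiv), CH2Cl2, 0 °C; short silica plug, used at once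
Reagents that add atoms: tetrabromomethane, BrC(Br)(Br)Br
Why: Appel bromination replaces the primary benzylic hydroxyl under neutral conditions, which spares the silyl ether and avoids acid-induced ionisation of the electron-rich benzylic position.

Step 12
Reactants: 17 benzylic bromide (two molecules)
Product: 18 1,2-bis{4-(triisopropylsilyloxy)-3-[(1S)-1,2,2-trimethylcyclopentyl]phenyl}ethane
Conditions: SmI2 (1.1 equiv per bromide, 0.1 M in THF), rt
Reagents that add atoms: none
Why: Wurtz-type reductive homocoupling: divalent samarium gives one electron to each C–Br bond and the benzyl radical/benzylsamarium species forms the central CH2–CH2 bond, a fast process for benzylic bromides that leaves silyl ethers alone and takes place far from the bulky meta substituent.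

Step 13
Reactants: 18 bis(silyl ether)
Product: 19 4,4'-(ethane-1,2-diyl)bis{2-[(1S)-1,2,2-trimethylcyclopentyl]phenol}
Conditions: Bu4NF (2.5 equiv), THF, 0 °C to rt
Reagents that add atoms: none
Why: Fluoride-induced desilylation, driven by Si–F bond formation and the good phenoxide leaving group, frees both phenols without touching anything else.

Step 14
Reactants: 19 bisphenol
Product: 20 5,5'-(ethane-1,2-diyl)bis{2-hydroxy-3-[(1S)-1,2,2-trimethylcyclopentyl]benzaldehyde}
Conditions: MgCl2 (4 equiv), Et3N (8 equiv), (CH2O)n (14 equiv), MeCN, reflux; aq. HCl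
Reagents that add atoms: paraformaldehyde (as formaldehyde), C=O
Why: Casnati–Skattebøl ortho-formylation delivers formaldehyde within the magnesium phenoxide chelate and so reacts only ortho to oxygen, where C3 is the single open position (C1 and C5 are substituted); 2-tert-alkylphenols are standard substrates for it.

Step 15
Reactants: 20 bis(salicylaldehyde)
Product: 22 5,5'-(ethane-1,2-diyl)bis{3-[(1S)-1,2,2-trimethylcyclopentyl]benzene-1,2-diol} (target), via bis(aryl formate) 21 (not isolated)
Conditions: 30% aq. H2O2 (2.5 equiv), NaOH (2.5 equiv), degassed THF/H2O, Ar, 0 °C to rt; aq. HCl, Na2S2O4 wash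
Reagents that add atoms: hydrogen peroxide, OO
Why: Dakin oxidation: hydroperoxide adds to each formyl group, the electron-rich ortho-oxido aryl group migrates to oxygen, and the formate is hydrolysed in situ, while exclusion of air and a reducing work-up protect the catechol.

Compound list
1 | (1S,3R)-(−)-camphoric acid | OC(=O)[C@@]1(C)CC[C@@H](C(O)=O)C1(C)C | starting material
2 | dimethyl (1S,3R)-1,2,2-trimethylcyclopentane-1,3-dicarboxylate | COC(=O)[C@@]1(C)CC[C@@H](C(=O)OC)C1(C)C | intermediate
3 | (1R,3S)-3-(methoxycarbonyl)-2,2,3-trimethylcyclopentane-1-carboxylic acid | COC(=O)[C@@]1(C)CC[C@@H](C(O)=O)C1(C)C | intermediate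
4 | 1-(1,3-dioxoisoindolin-2-yl) 3-methyl (1R,3S)-2,2,3-trimethylcyclopentane-1,3-dicarboxylate | COC(=O)[C@@]1(C)CC[C@@H](C(=O)ON2C(=O)c3ccccc3C2=O)C1(C)C | intermediate
5 | methyl (1S)-1,2,2-trimethylcyclopentane-1-carboxylate | COC(=O)[C@@]1(C)CCCC1(C)C | intermediate
6 | [(1S)-1,2,2-trimethylcyclopentyl]methanol | OC[C@@]1(C)CCCC1(C)C | intermediate
7 | (1S)-1,2,2-trimethylcyclopentane-1-carbaldehyde | O=C[C@@]1(C)CCCC1(C)C | intermediate
8 | (1S)-1-ethynyl-1,2,2-trimethylcyclopentane | C#C[C@@]1(C)CCCC1(C)C | intermediate
9 | triisopropylsilyl triflate | CC(C)[Si](OS(=O)(=O)C(F)(F)F)(C(C)C)C(C)C | starting material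
10 | lithium [(1S)-1,2,2-trimethylcyclopentyl]acetylide | [Li+].[C-]#C[C@@]1(C)CCCC1(C)C | intermediate
11 | lithium [(1S)-1,2,2-trimethylcyclopentyl]ethynolate | [Li+].[O-]C#C[C@@]1(C)CCCC1(C)C | intermediate
12 | triisopropyl{[(1S)-1,2,2-trimethylcyclopentyl]ethynyloxy}silane | CC(C)[Si](OC#C[C@@]1(C)CCCC1(C)C)(C(C)C)C(C)C | intermediate
13 | methyl coumalate | COC(=O)C1=COC(=O)C=C1 | starting material
14 | methyl 3-oxo-5-(triisopropylsilyloxy)-6-[(1S)-1,2,2-trimethylcyclopentyl]-2-oxabicyclo[2.2.2]octa-5,7-diene-8-carboxylate (both bridgehead epimers) | O=C1OC2C(C(=O)OC)=CC1C(O[Si](C(C)C)(C(C)C)C(C)C)=C2[C@@]3(C)CCCC3(C)C | intermediate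
15 | methyl 4-(triisopropylsilyloxy)-3-[(1S)-1,2,2-trimethylcyclopentyl]benzoate | COC(=O)c1ccc(O[Si](C(C)C)(C(C)C)C(C)C)c([C@@]2(C)CCCC2(C)C)c1 | intermediate
16 | {4-(triisopropylsilyloxy)-3-[(1S)-1,2,2-trimethylcyclopentyl]phenyl}methanol | OCc1ccc(O[Si](C(C)C)(C(C)C)C(C)C)c([C@@]2(C)CCCC2(C)C)c1 | intermediate
17 | {4-(bromomethyl)-2-[(1S)-1,2,2-trimethylcyclopentyl]phenoxy}triisopropylsilane | BrCc1ccc(O[Si](C(C)C)(C(C)C)C(C)C)c([C@@]2(C)CCCC2(C)C)c1 | intermediate
18 | 1,2-bis{4-(triisopropylsilyloxy)-3-[(1S)-1,2,2-trimethylcyclopentyl]phenyl}ethane | CC(C)[Si](C(C)C)(C(C)C)Oc1ccc(CCc2ccc(O[Si](C(C)C)(C(C)C)C(C)C)c([C@@]3(C)CCCC3(C)C)c2)cc1[C@@]4(C)CCCC4(C)C | intermediate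
19 | 4,4'-(ethane-1,2-diyl)bis{2-[(1S)-1,2,2-trimethylcyclopentyl]phenol} | Oc1ccc(CCc2ccc(O)c([C@@]3(C)CCCC3(C)C)c2)cc1[C@@]4(C)CCCC4(C)C | intermediate
20 | 5,5'-(ethane-1,2-diyl)bis{2-hydroxy-3-[(1S)-1,2,2-trimethylcyclopentyl]benzaldehyde} | O=Cc1cc(CCc2cc(C=O)c(O)c([C@@]3(C)CCCC3(C)C)c2)cc([C@@]4(C)CCCC4(C)C)c1O | intermediate
21 | ethane-1,2-diylbis{2-hydroxy-3-[(1S)-1,2,2-trimethylcyclopentyl]-5,1-phenylene} diformate | O=COc1cc(CCc2cc(OC=O)c(O)c([C@@]3(C)CCCC3(C)C)c2)cc([C@@]4(C)CCCC4(C)C)c1O | intermediate
22 | 5,5'-(ethane-1,2-diyl)bis{3-[(1S)-1,2,2-trimethylcyclopentyl]benzene-1,2-diol} | CC1(C)CCC[C@]1(C)c1cc(CCc2cc(O)c(O)c([C@@]3(C)CCCC3(C)C)c2)cc(O)c1O | target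

Total step count: 15. Longest linear sequence: 15 steps (1 to 22). From step 12 on, each operation treats both halves at once.

Steps most likely to fail

1. **Step 9 (key step).**
   - Risk: the cycloaddition may be slower than thermal O-to-C silyl migration or adventitious protonation of the ynol ether. The silyloxy and tert-alkyl groups are pressed together as the alkyne carbons rehybridise.
   - Fallback, from 11 back to 15: the two-carbon partner is moved to the alkene oxidation level. There the nucleophilicity is much higher and aromatisation occurs by elimination.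
   - The ynolate 11, made from 8 as in step 8, is quenched with aqueous HCl instead of 9. Protonation to the ketene and hydration should give (R)-2-(1,2,2-trimethylcyclopentyl)acetic acid F1. The spatial arrangement is the same; the descriptor changes only because CH2CO2H ranks below C2'.
   - Double deprotonation with LiN(i-Pr)2 (2.2 equiv, THF) and silylation with Me3SiCl should give the ketene bis(trimethylsilyl) acetal F2.
   - Heating F2 with 13 in toluene follows the established ketene acetal/coumalate benzannulation: bonding of the β-carbon to C6, closure at C3, loss of CO2, and elimination of silanol. A mild acidic work-up should deliver methyl 4-hydroxy-3-[(1S)-1,2,2-trimethylcyclopentyl]benzoate F3.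
   - Silylation of F3 with 9 and 2,6-lutidine in CH2Cl2 returns 15.

2. **Step 8.**
   - Risk: incomplete oxygen transfer from the peroxide to the acetylide, or silylation of the ynolate at carbon instead of oxygen.
   - Fallback, from 8 back to 11: the oxygen is brought in through hypervalent iodine chemistry, which works best for bulky alkynes.
   - Heating 8 with PhI(OH)OTs in CHCl3 should give [(1S)-1,2,2-trimethylcyclopentyl]ethynyl(phenyl)iodonium tosylate F4.
   - Catalytic AgOTf in MeCN should collapse F4 to [(1S)-1,2,2-trimethylcyclopentyl]ethynyl tosylate F5.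
   - MeLi in THF at −78 °C attacks sulfur of F5 and releases the lithium ynolate 11 free of peroxide and alkoxide. It is then silylated with 9 as in step 8.

3. **Step 12.**
   - Risk: reduction of the benzylic intermediate to the methylarene instead of dimerisation, or loss of bromide from the electron-rich benzylic bromide during handling.
   - Fallback, from 16 back to 18: the central bond is made as an alkene from the carbonyl level.
   - MnO2 in CH2Cl2 should oxidise 16 to 4-(triisopropylsilyloxy)-3-[(1S)-1,2,2-trimethylcyclopentyl]benzaldehyde F6.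
   - McMurry coupling of F6 (TiCl4, Zn, pyridine, THF, reflux) should give the symmetrical stilbene F7. Its alkene geometry is irrelevant.
   - Hydrogenation of F7 (H2, Pd on carbon, EtOAc) returns 18.

Further compounds
F1 | step 9 | (R)-2-(1,2,2-trimethylcyclopentyl)acetic acid | OC(=O)C[C@@]1(C)CCCC1(C)C
F2 | step 9 | {2-[(1R)-1,2,2-trimethylcyclopentyl]ethene-1,1-diyl}bis(oxy)bis(trimethylsilane) | C[Si](C)(C)OC(O[Si](C)(C)C)=C[C@@]1(C)CCCC1(C)C
F3 | step 9 | methyl 4-hydroxy-3-[(1S)-1,2,2-trimethylcyclopentyl]benzoate | COC(=O)c1ccc(O)c([C@@]2(C)CCCC2(C)C)c1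
F4 | step 8 | [(1S)-1,2,2-trimethylcyclopentyl]ethynyl(phenyl)iodonium tosylate | Cc1ccc(cc1)S(=O)(=O)[O-].c1ccc(cc1)[I+]C#C[C@@]2(C)CCCC2(C)C
F5 | step 8 | [(1S)-1,2,2-trimethylcyclopentyl]ethynyl 4-methylbenzenesulfonate | Cc1ccc(cc1)S(=O)(=O)OC#C[C@@]2(C)CCCC2(C)C
F6 | step 12 | 4-(triisopropylsilyloxy)-3-[(1S)-1,2,2-trimethylcyclopentyl]benzaldehyde | O=Cc1ccc(O[Si](C(C)C)(C(C)C)C(C)C)c([C@@]2(C)CCCC2(C)C)c1
F7 | step 12 | (E)-1,2-bis{4-(triisopropylsilyloxy)-3-[(1S)-1,2,2-trimethylcyclopentyl]phenyl}ethene | CC(C)[Si](C(C)C)(C(C)C)Oc1ccc(/C=C/c2ccc(O[Si](C(C)C)(C(C)C)C(C)C)c([C@@]3(C)CCCC3(C)C)c2)cc1[C@@]4(C)CCCC4(C)C
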